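**Retrosynthetic overview**
1. Target 27 ⇐ C3‑O‑MOM ether 26 (late unmasking); the C6 carbinol comes from a 1,3‑syn reduction of β‑hydroxy ketone 23.
2. 23 ⇐ isoxazoline 21 (N–O cleavage) ⇐ nitrile oxide from oxime 9 + alkene 18; the cycloaddition sets the C4–O bond anti to the allylic OMOM.
3. 18 ⇐ myristoylation of alcohol 16 ⇐ Brown syn‑alkoxyallylboration of acetaldehyde with allyl MOM ether; the ester is placed on the correct oxygen before any other hydroxyl exists.
4. 9 ⇐ aldehyde 8 ⇐ ester 6 ⇐ serine amide 4 of 2‑(oxazol‑5‑yl)acetic acid 1.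
5. Ring order: the 5‑substituted oxazole is bought in 1; the 2,4‑disubstituted oxazole is built in step 2 (through an oxazoline); the isoxazoline is a temporary ring, formed in step 7 and opened in step 8.

Assumption: 1 and 10 are taken as catalogue compounds, and the minor diastereomers from steps 7 and 9 are removed by chromatography.

**Step 1**
Reactants: 1 2‑(1,3‑oxazol‑5‑yl)acetic acid; 2 methyl L‑serinate hydrochloride
Product: 4 methyl (2S)-3-hydroxy-2-[2-(1,3-oxazol-5-yl)acetamido]propanoate, via acyl imidazole 3 (not isolated)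
Conditions: CDI, THF, rt, 1 h; then 2, Et3N, rt
Reagents that add atoms: none
Why: CDI amide coupling through the acyl imidazole, whose aminolysis by the serine amine is much faster than acylation of the primary hydroxyl.

**Step 2**
Reactants: 4 methyl (2S)-3-hydroxy-2-[2-(1,3-oxazol-5-yl)acetamido]propanoate
Product: 6 methyl 2-(1,3-oxazol-5-ylmethyl)-1,3-oxazole-4-carboxylate, via oxazoline 5 (not isolated)
Conditions: (MeOCH2CH2)2NSF3, CH2Cl2, −20 °C; then BrCCl3, DBU, 0 °C to rt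
Reagents that add atoms: none
Why: Wipf–Williams one‑pot oxazole synthesis, in which cyclodehydration of the β‑hydroxy amide gives the oxazoline and BrCCl3/DBU dehydrogenates it by bromination–elimination at the most acidic C4–H (the serine stereocentre is deliberately lost).

**Step 3**
Reactants: 6 methyl 2-(1,3-oxazol-5-ylmethyl)-1,3-oxazole-4-carboxylate
Product: 8 2-(1,3-oxazol-5-ylmethyl)-1,3-oxazole-4-carbaldehyde, via aluminium hemiacetal 7 (not isolated)
Conditions: i-Bu2AlH (1.6 equiv), CH2Cl2, −78 °C; MeOH, then aq. KNaC4H4O6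
Reagents that add atoms: none
Why: Partial hydride reduction of the ester, which stops at the tetrahedral aluminium hemiacetal at −78 °C and releases the aldehyde only on work‑up.

**Step 4**
Reactants: 8 2-(1,3-oxazol-5-ylmethyl)-1,3-oxazole-4-carbaldehyde
Product: 9 (E)-2-(1,3-oxazol-5-ylmethyl)-1,3-oxazole-4-carbaldehyde oxime
Conditions: NH2OH·HCl, NaOAc, EtOH/H2O, rt
Reagents that add atoms: hydroxylamine hydrochloride, Cl.NO
Why: Oxime condensation of the unhindered heteroaryl aldehyde under buffered conditions.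

**Step 5**
Reactants: 10 allyl methoxymethyl ether; 11 acetaldehyde
Product: 16 (2S,3S)-3-(methoxymethoxy)pent-4-en-2-ol, via allyllithium 12 (not isolated), via lithium borate 13 (not isolated), via allylborane 14 (not isolated), via borinate ester 15 (not isolated)
Conditions: s-BuLi, THF, −78 °C; (+)-Ipc2BOMe [from (−)-α-pinene], −78 °C; BF3·OEt2, then 11, −78 °C to rt; NaOH, H2O2, rt
Reagents that add atoms: none
Why: Brown asymmetric γ‑alkoxyallylboration through a closed chair transition state, where the Z geometry of the allylborane gives the syn 2,3‑relationship and the isopinocampheyl groups direct attack to the Re face of acetaldehyde, setting (2S) and (3S) together (about 90% ee expected).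

**Step 6**
Reactants: 16 (2S,3S)-3-(methoxymethoxy)pent-4-en-2-ol; 17 tetradecanoyl chloride
Product: 18 (2S,3S)-3-(methoxymethoxy)pent-4-en-2-yl tetradecanoate
Conditions: pyridine, 4-(dimethylamino)pyridine (0.1 equiv), CH2Cl2, 0 °C to rt
Reagents that add atoms: none
Why: Nucleophilic acyl substitution on the only free hydroxyl, with no change at either stereocentre.

**Step 7**
Reactants: 9 (E)-2-(1,3-oxazol-5-ylmethyl)-1,3-oxazole-4-carbaldehyde oxime (1.5 equiv); 18 (2S,3S)-3-(methoxymethoxy)pent-4-en-2-yl tetradecanoate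
Product: 21 (1R,2S)-1-(methoxymethoxy)-1-{(5S)-3-[2-(1,3-oxazol-5-ylmethyl)-1,3-oxazol-4-yl]-4,5-dihydro-1,2-oxazol-5-yl}propan-2-yl tetradecanoate, via hydroximoyl chloride 19 (not isolated), via nitrile oxide 20 (not isolated)
Conditions: N-chlorosuccinimide, pyridine (0.05 equiv), CHCl3, 40 °C; then 18, Et3N (syringe pump), 0 °C to rt
Reagents that add atoms: none
Why: Huisgen nitrile oxide–alkene 1,3‑dipolar cycloaddition, regioselective for the 5‑substituted isoxazoline, in which the allylic OMOM sits "inside" in the transition state so the new C–O bond forms anti to it and sets the (5S) centre (about 4–6:1 expected).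

**Step 8**
Reactants: 21 (the isoxazoline from step 7)
Product: 23 (2S,3S,4S)-4-hydroxy-3-(methoxymethoxy)-6-oxo-6-[2-(1,3-oxazol-5-ylmethyl)-1,3-oxazol-4-yl]hexan-2-yl tetradecanoate, via hydroxy imine 22 (not isolated)
Conditions: H2 (1 atm), Raney Ni, B(OH)3, MeOH/H2O (5:1), rt
Reagents that add atoms: water, O
Why: Hydrogenolytic N–O cleavage of the isoxazoline followed by boric‑acid‑buffered hydrolysis of the β‑hydroxy imine unmasks the aldol without touching a stereocentre, the ester, the acetal or the oxazoles.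

**Step 9**
Reactants: 23 (the β‑hydroxy ketone from step 8)
Product: 26 (2S,3S,4S,6R)-4,6-dihydroxy-3-(methoxymethoxy)-6-[2-(1,3-oxazol-5-ylmethyl)-1,3-oxazol-4-yl]hexan-2-yl tetradecanoate, via boron chelate 24 (not isolated), via cyclic borate 25 (not isolated)
Conditions: Et2BOMe, THF/MeOH (4:1), −78 °C; NaBH4, −78 °C; AcOH, then MeOH co-evaporation
Reagents that add atoms: none
Why: Narasaka–Prasad reduction, in which external hydride attacks the six‑membered diethylboron chelate axially to give the 1,3‑syn diol and so sets (6R), while the ester is inert to NaBH4 at −78 °C.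

**Step 10**
Reactants: 26 (the MOM‑protected diol from step 9)
Product: 27 (2S,3S,4S,6R)-3,4,6-trihydroxy-6-[2-(1,3-oxazol-5-ylmethyl)-1,3-oxazol-4-yl]hexan-2-yl tetradecanoate (CNP0256493.1)
Conditions: ZnBr2 (excess), n-PrSH, CH2Cl2, 0 °C, 15 min
Reagents that add atoms: none
Why: Lewis acid–thiol cleavage of the MOM acetal, in which ZnBr2 activates the acetal and the thiol captures the methoxymethyl cation, freeing the C3 hydroxyl under non‑basic, non‑aqueous conditions that should leave the neighbouring ester in place.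

**Compound list**
1 | 2-(1,3-oxazol-5-yl)acetic acid | OC(=O)Cc1cnco1 | starting material
2 | methyl L-serinate hydrochloride, (2S) | Cl.COC(=O)[C@@H](N)CO | starting material
3 | 1-(1H-imidazol-1-yl)-2-(1,3-oxazol-5-yl)ethan-1-one | O=C(Cc1cnco1)n1ccnc1 | intermediate
4 | methyl (2S)-3-hydroxy-2-[2-(1,3-oxazol-5-yl)acetamido]propanoate | COC(=O)[C@H](CO)NC(=O)Cc1cnco1 | intermediate
5 | methyl (4S)-2-(1,3-oxazol-5-ylmethyl)-4,5-dihydro-1,3-oxazole-4-carboxylate | COC(=O)[C@@H]1COC(Cc2cnco2)=N1 | intermediate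
6 | methyl 2-(1,3-oxazol-5-ylmethyl)-1,3-oxazole-4-carboxylate | COC(=O)c1coc(Cc2cnco2)n1 | intermediate
7 | diisobutylaluminium hemiacetal of 6 (O-aluminated methyl hemiacetal, carbinol centre undefined) | COC(O[Al](CC(C)C)CC(C)C)c1coc(Cc2cnco2)n1 | intermediate
8 | 2-(1,3-oxazol-5-ylmethyl)-1,3-oxazole-4-carbaldehyde | O=Cc1coc(Cc2cnco2)n1 | intermediate
9 | (E)-2-(1,3-oxazol-5-ylmethyl)-1,3-oxazole-4-carbaldehyde oxime | O/N=C/c1coc(Cc2cnco2)n1 | intermediate
10 | allyl methoxymethyl ether [3-(methoxymethoxy)prop-1-ene] | C=CCOCOC | starting material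
11 | acetaldehyde | CC=O | starting material
12 | [(Z)-3-(methoxymethoxy)allyl]lithium | [Li+].[CH2-]/C=C\OCOC | intermediate
13 | lithium methoxy[(2Z)-3-(methoxymethoxy)prop-2-en-1-yl]bis[(1S,2R,3S,5S)-2,6,6-trimethylbicyclo[3.1.1]heptan-3-yl]borate | [Li+].CO[B-](C/C=C\OCOC)([C@H]1C[C@H]2C[C@@H]([C@@H]1C)C2(C)C)[C@H]1C[C@H]2C[C@@H]([C@@H]1C)C2(C)C | intermediate
14 | [(2Z)-3-(methoxymethoxy)prop-2-en-1-yl]bis[(1S,2R,3S,5S)-2,6,6-trimethylbicyclo[3.1.1]heptan-3-yl]borane | COCO/C=C\CB([C@H]1C[C@H]2C[C@@H]([C@@H]1C)C2(C)C)[C@H]1C[C@H]2C[C@@H]([C@@H]1C)C2(C)C | intermediate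
15 | (2S,3S)-3-(methoxymethoxy)pent-4-en-2-yl bis[(1S,2R,3S,5S)-2,6,6-trimethylbicyclo[3.1.1]heptan-3-yl]borinate | C[C@H](OB([C@H]1C[C@H]2C[C@@H]([C@@H]1C)C2(C)C)[C@H]1C[C@H]2C[C@@H]([C@@H]1C)C2(C)C)[C@@H](OCOC)C=C | intermediate
16 | (2S,3S)-3-(methoxymethoxy)pent-4-en-2-ol | C[C@H](O)[C@@H](OCOC)C=C | intermediate
17 | tetradecanoyl chloride (myristoyl chloride) | CCCCCCCCCCCCCC(Cl)=O | starting material
18 | (2S,3S)-3-(methoxymethoxy)pent-4-en-2-yl tetradecanoate | CCCCCCCCCCCCCC(=O)O[C@@H](C)[C@@H](OCOC)C=C | intermediate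
19 | (Z)-N-hydroxy-2-(1,3-oxazol-5-ylmethyl)-1,3-oxazole-4-carboximidoyl chloride | O/N=C(\Cl)c1coc(Cc2cnco2)n1 | intermediate
20 | 2-(1,3-oxazol-5-ylmethyl)-1,3-oxazole-4-carbonitrile oxide | [O-][N+]#Cc1coc(Cc2cnco2)n1 | intermediate
21 | (1R,2S)-1-(methoxymethoxy)-1-{(5S)-3-[2-(1,3-oxazol-5-ylmethyl)-1,3-oxazol-4-yl]-4,5-dihydro-1,2-oxazol-5-yl}propan-2-yl tetradecanoate | CCCCCCCCCCCCCC(=O)O[C@@H](C)[C@@H](OCOC)[C@@H]1CC(c2coc(Cc3cnco3)n2)=NO1 | intermediate
22 | (2S,3S,4S)-4-hydroxy-6-imino-3-(methoxymethoxy)-6-[2-(1,3-oxazol-5-ylmethyl)-1,3-oxazol-4-yl]hexan-2-yl tetradecanoate | CCCCCCCCCCCCCC(=O)O[C@@H](C)[C@@H](OCOC)[C@@H](O)CC(=N)c1coc(Cc2cnco2)n1 | intermediate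
23 | (2S,3S,4S)-4-hydroxy-3-(methoxymethoxy)-6-oxo-6-[2-(1,3-oxazol-5-ylmethyl)-1,3-oxazol-4-yl]hexan-2-yl tetradecanoate | CCCCCCCCCCCCCC(=O)O[C@@H](C)[C@@H](OCOC)[C@@H](O)CC(=O)c1coc(Cc2cnco2)n1 | intermediate
24 | (2S,3S,4S)-4-[(diethylboranyl)oxy]-3-(methoxymethoxy)-6-oxo-6-[2-(1,3-oxazol-5-ylmethyl)-1,3-oxazol-4-yl]hexan-2-yl tetradecanoate (boron chelated to the ketone) | CCCCCCCCCCCCCC(=O)O[C@@H](C)[C@@H](OCOC)[C@@H](OB(CC)CC)CC(=O)c1coc(Cc2cnco2)n1 | intermediate
25 | sodium (4S,6R)-2,2-diethyl-4-[(1S,2S)-1-(methoxymethoxy)-2-(tetradecanoyloxy)propyl]-6-[2-(1,3-oxazol-5-ylmethyl)-1,3-oxazol-4-yl]-1,3,2-dioxaborinan-2-uide | [Na+].CCCCCCCCCCCCCC(=O)O[C@@H](C)[C@@H](OCOC)[C@@H]1C[C@H](c2coc(Cc3cnco3)n2)O[B-](CC)(CC)O1 | intermediate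
26 | (2S,3S,4S,6R)-4,6-dihydroxy-3-(methoxymethoxy)-6-[2-(1,3-oxazol-5-ylmethyl)-1,3-oxazol-4-yl]hexan-2-yl tetradecanoate | CCCCCCCCCCCCCC(=O)O[C@@H](C)[C@@H](OCOC)[C@@H](O)C[C@@H](O)c1coc(Cc2cnco2)n1 | intermediate
27 | (2S,3S,4S,6R)-3,4,6-trihydroxy-6-[2-(1,3-oxazol-5-ylmethyl)-1,3-oxazol-4-yl]hexan-2-yl tetradecanoate | CCCCCCCCCCCCCC(=O)O[C@@H](C)[C@@H](O)[C@@H](O)C[C@@H](O)c1coc(Cc2cnco2)n1 | target

**Step count**
Total: 10 steps. Longest linear sequence: 8 steps (steps 1, 2, 3, 4, 7, 8, 9, 10); steps 5 and 6 form the two‑step side branch that joins at step 7.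

**Steps most likely to fail**

Step 7 (cycloaddition). The facial selectivity from an acyclic allylic ether may be modest, and the nitrile oxide can dimerise. The fallback sets out from 6 and 18 and comes back at 23. Ester 6 is converted with Me3Al/MeNH(OMe)·HCl into the N‑methoxy‑N‑methyl amide F1. MeMgBr at −78 °C then gives the methyl ketone F2, and Me3SiOSO2CF3/Et3N gives the trimethylsilyl enol ether F3. In parallel, alkene 18 is ozonised (O3, CH2Cl2, −78 °C; PPh3) to the α‑alkoxy aldehyde F4. A BF3·OEt2‑mediated Mukaiyama aldol addition of F3 to F4 at −78 °C goes through an open transition state under Felkin–Anh control, reinforced by the syn β‑oxygen. It gives the 3,4‑anti β‑hydroxy ketone 23 directly, so the isoxazoline and its N–O cleavage are bypassed.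

Step 10 (final MOM removal). The freed or neighbouring hydroxyls could capture the acetal carbon as a cyclic formal, and the Lewis acid could promote migration of the ester to the new adjacent hydroxyl. The fallback sets out from 21 and comes back at 27. The MOM ether is cleaved at the isoxazoline stage, where no free hydroxyl is nearby (Me2BBr, CH2Cl2, −78 °C; aq. NaHCO3), to give the hydroxy isoxazoline F5. Raney Ni/H2/B(OH)3 then gives the dihydroxy ketone F6. Et2BOMe (2.2 equiv)/NaBH4 at −78 °C reduces F6 1,3‑syn to 27, so the last operation is a cold reduction and no Lewis acid meets the free triol.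

Step 3 (half‑reduction). The oxazole nitrogens bind aluminium, so over‑reduction to the alcohol or incomplete conversion is common. The fallback sets out from 6 and comes back at 8. Full reduction with LiAlH4 (THF, 0 °C) gives the primary alcohol F7, and MnO2 (CH2Cl2, rt) oxidises this activated heteroaryl carbinol back to aldehyde 8.

**Further compounds**
F1 | step 7 | N-methoxy-N-methyl-2-(1,3-oxazol-5-ylmethyl)-1,3-oxazole-4-carboxamide | CON(C)C(=O)c1coc(Cc2cnco2)n1
F2 | step 7 | 1-[2-(1,3-oxazol-5-ylmethyl)-1,3-oxazol-4-yl]ethan-1-one | CC(=O)c1coc(Cc2cnco2)n1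
F3 | step 7 | 2-(1,3-oxazol-5-ylmethyl)-4-[1-(trimethylsilyloxy)ethenyl]-1,3-oxazole | C=C(O[Si](C)(C)C)c1coc(Cc2cnco2)n1
F4 | step 7 | (2S,3R)-3-(methoxymethoxy)-4-oxobutan-2-yl tetradecanoate | CCCCCCCCCCCCCC(=O)O[C@@H](C)[C@@H](OCOC)C=O
F5 | step 10 | (1R,2S)-1-hydroxy-1-{(5S)-3-[2-(1,3-oxazol-5-ylmethyl)-1,3-oxazol-4-yl]-4,5-dihydro-1,2-oxazol-5-yl}propan-2-yl tetradecanoate | CCCCCCCCCCCCCC(=O)O[C@@H](C)[C@@H](O)[C@@H]1CC(c2coc(Cc3cnco3)n2)=NO1
F6 | step 10 | (2S,3S,4S)-3,4-dihydroxy-6-oxo-6-[2-(1,3-oxazol-5-ylmethyl)-1,3-oxazol-4-yl]hexan-2-yl tetradecanoate | CCCCCCCCCCCCCC(=O)O[C@@H](C)[C@@H](O)[C@@H](O)CC(=O)c1coc(Cc2cnco2)n1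
F7 | step 3 | [2-(1,3-oxazol-5-ylmethyl)-1,3-oxazol-4-yl]methanol | OCc1coc(Cc2cnco2)n1
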